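- Two questions stand for the flask below, after three earlier runs:

| flask | starting material | coupling partner | scavenger | remark | time |
|---|---|---|---|---|---|
| north-west | 0.10 mM | 0.80 mM | 0.060 mM | run made earlier |  |
| south | 0.15 mM | 0.80 mM | 0.060 mM | run made earlier |  |
| west | 0.20 mM | 0.80 mM | 0.090 mM | run made earlier |  |
| flask | 0.20 mM | 0.800 mM | 0.0600 mM |  | 3.0 min |

- north-west (time / min: starting material / %, target / %): 0.250: 80.4, 19.1; 0.667: 61.4, 37.5; 1.50: 48.6, 52.6; 4.00: 36.6, 59.4
- south (time / min: starting material / %, target / %): 0.250: 78.9, 18.7; 0.667: 63.5, 34.5; 1.50: 53.8, 45.3; 4.00: 54.8, 43.3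
- west (time / min: starting material / %, target / %): 0.417: 71.6, 27.3; 1.33: 54.0, 45.2; 2.50: 51.5, 45.4; 4.00: 52.9, 47.5

(scatter of a reading: 1 percentage point)

* part of the starting material that has reacted at 3.0 min
* share of the unused coupling partner that is free and not bound as idle adduct, at 3.0 min

- the numbers in the tables scatter by 1 percentage point (one standard deviation)
- the earlier runs do not show how much of coupling partner is bound; that part of a forecast is a guess

- South lies flat, with starting material at 53.8% after 1.50 min and 54.8% after 4.00 min, so this flask is reckoned as stalled by 3.0 min.
- At 4.00 min, south has converted 0.0678 mM and west 0.0942 mM, each just above its scavenger charge.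
- Converted amount times its excess over the scavenger charge, divided by [starting material] left, reads 0.00643 mM in south and 0.00374 mM in west, both charged with 0.80 mM of coupling partner like this flask, with a mean of 0.00509 mM: the stall quotient, a reading carrying the scatter.
- At one extreme the quotient is zero and conversion stops at the scavenger charge, 30.0% of this flask's starting material.
- At the other, the excess keeps the size it has at that stop, where most starting material remains: 0.0719 mM, or 35.9%.
- Putting that answer back gives 0.0691 mM, so the reckoning puts c in this flask at about 34.5%.
- Were the whole excess bound, and coupling partner used by nothing else, the free share would be 98.8%.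
- The forecast gives 35% and 90%, calling the second “a guess”; this reckoning agrees on c and parts on the free share.
- The flask gives 36.6% and 99.5%.

    starting material + coupling partner ⇌ intermediate (K = 470 M⁻¹, k = 26.0 M⁻¹ s⁻¹)
    coupling partner + released group ⇌ idle adduct, settled at all times (K = 940 M⁻¹)
    intermediate ⇌ target + released group (K = 4.60 × 10⁻⁵ M, k = 0.920 s⁻¹)
    scavenger + released group → scavenged by-product (k = 38000 M⁻¹ s⁻¹)
    2 coupling partner → self-condensation product (k = 22.0 M⁻¹ s⁻¹)

- In this flask, the step of starting material with coupling partner and the self-condensation ran side by side, with half of their turnover up to 3.0 min done by 0.215 min and 0.331 min: after 0.300 min, coupling partner stood at 57.6% of its charge and scavenger at 34.2%. Scavenger, the limiting reagent, stood at 0% by 1.50 min, and starting material went from 60.4% then to 63.4% at 3.00 min. The flask's own quotient at 3.0 min is 0.00766 mM.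
- In a neighbour flask with 0.024 mM of scavenger, the same rounds give 0.0613 mM and then 0.0355 mM, so the estimate of c goes from 30.7% to 17.8%; that flask gives 23.6%.

All runs are calculated on assumed constants, and the scatter is random.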